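**Retrosynthetic overview**
- Target 33 comes from its heptadecamethyl ether 32 by BBr3; 32 is cut at E C6–O–F C1 into pentamer phenol 28 and the ring F–G bromide 31 (Ullmann coupling).
- Rings E and D are added one at a time to the growing phenol by Ullmann coupling with bromo-dimethoxybenzaldehydes 25 and 21, each formyl group then becoming the next phenol oxygen by Baeyer–Villiger oxidation; ring A is joined to B C1–OH with iodide 18.
- Feature used: ring B C4 carries the ether oxygen to ring C C1 and sits between the hydroxylated B C3 and B C5, with a further oxygen para at B C1. This 2-aryloxy-5-oxyresorcinol is what a 4-alkoxy-6-(aryloxymethyl)-2-pyranone gives when it is opened and reclosed by Claisen condensation, so the B–C ether needs no aryl–oxygen coupling.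
- Pyranone 12 comes from ring C phenol 5 through amide 7, dioxinone 8 and thermolysis; 5 comes from 2,3,4-trimethoxyphenol 1 by directed metalation and hydroxylation.
- Ring order: rings C, A, D, E, F and G are bought as arenes; the only ring construction is the lactone ring (step 5) and then ring B (step 7).

Key step: step 7

Remark: rings are lettered A (2,4,6-trihydroxyphenoxy end) to G (3,4,5-trihydroxyphenyl end); in rings B, D and F, C1 bears the oxygen toward the A side and C4 the oxygen toward the G side, and in rings C and E, C1 bears the oxygen toward the A side and C6 the oxygen toward the G side; the target has no stereocenter, and compounds 1, 6, 8, 18, 21, 25, 29 and 30 are taken as purchasable.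

**Step 1**
Reactants: 1 2,3,4-trimethoxyphenol
Product: 2 1,2,3-trimethoxy-4-(methoxymethoxy)benzene
Conditions: NaH, MOMCl, DMF, 0 °C → rt
Reagents that add atoms: chloromethyl methyl ether, COCCl
Why: Williamson-type O-alkylation of the phenoxide by the reactive chloromethyl ether should be clean, and the acetal serves both as the protecting group of the later C C6 oxygen and as the directing group for step 2.

**Step 2**
Reactants: 2 1,2,3-trimethoxy-4-(methoxymethoxy)benzene
Product: 5 2-(methoxymethoxy)-3,4,5-trimethoxyphenol, via aryllithium 3 (not isolated), via dimethyl arylboronate 4 (not isolated)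
Conditions: n-BuLi, THF, 0 °C; B(OMe)3, −78 °C → rt; AcOH, 30% H2O2, 0 °C → rt
Reagents that add atoms: hydrogen peroxide, OO
Why: Directed ortho-metalation should take place at the one ring hydrogen next to the chelating methoxymethoxy group (a stronger director than the methoxy group beside the other hydrogen), and borylation followed by peroxide oxidation (1,2-shift of aryl from boron to oxygen) turns the C–Li bond into the C–OH of ring C C1.

**Step 3**
Reactants: 5 2-(methoxymethoxy)-3,4,5-trimethoxyphenol; 6 2-chloro-N-methoxy-N-methylacetamide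
Product: 7 N-methoxy-2-[2-(methoxymethoxy)-3,4,5-trimethoxyphenoxy]-N-methylacetamide
Conditions: K2CO3, NaI (cat.), DMF, 60 °C
Reagents that add atoms: none
Why: Williamson ether synthesis of the phenoxide with an α-chloro amide under iodide catalysis is reliable and installs the aryloxyacetyl unit directly as an N-methoxy-N-methylamide.

**Step 4**
Reactants: 7 N-methoxy-2-[2-(methoxymethoxy)-3,4,5-trimethoxyphenoxy]-N-methylacetamide; 8 2,2,6-trimethyl-4H-1,3-dioxin-4-one
Product: 9 6-{3-[2-(methoxymethoxy)-3,4,5-trimethoxyphenoxy]-2-oxopropyl}-2,2-dimethyl-4H-1,3-dioxin-4-one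
Conditions: 8 (2.2 equiv), LiN(i-Pr)2, THF, −78 °C; then 7, −78 → −20 °C; AcOH
Reagents that add atoms: none
Why: The lithium dienolate of 8 should be acylated at its terminal carbon by the N-methoxy-N-methylamide (Weinreb ketone synthesis), the chelated tetrahedral adduct preventing over-addition and proton transfer until the quench.

**Step 5**
Reactants: 9 6-{3-[2-(methoxymethoxy)-3,4,5-trimethoxyphenoxy]-2-oxopropyl}-2,2-dimethyl-4H-1,3-dioxin-4-one
Product: 11 4-hydroxy-6-{[2-(methoxymethoxy)-3,4,5-trimethoxyphenoxy]methyl}-2H-pyran-2-one, via acylketene 10 (not isolated)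
Conditions: PhMe, 110 °C
Reagents that add atoms: none
Why: Thermal retro-hetero-Diels–Alder loss of acetone should give the acylketene, which is trapped at once by the enol oxygen of the side-chain ketone to close the six-membered lactone.

**Step 6**
Reactants: 11 4-hydroxy-6-{[2-(methoxymethoxy)-3,4,5-trimethoxyphenoxy]methyl}-2H-pyran-2-one
Product: 12 4-(benzyloxy)-6-{[2-(methoxymethoxy)-3,4,5-trimethoxyphenoxy]methyl}-2H-pyran-2-one
Conditions: PhCH2OH, PPh3, DIAD, THF, 0 °C → rt
Reagents that add atoms: benzyl alcohol, OCc1ccccc1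
Why: The Mitsunobu reaction of the acidic 4-hydroxy-2-pyranone should alkylate the C4 oxygen selectively, avoiding the C3-benzylation that benzyl halides can cause.

**Step 7**
Reactants: 12 4-(benzyloxy)-6-{[2-(methoxymethoxy)-3,4,5-trimethoxyphenoxy]methyl}-2H-pyran-2-one
Product: 15 5-(benzyloxy)-2-[2-(methoxymethoxy)-3,4,5-trimethoxyphenoxy]benzene-1,3-diol, via ring-opened benzyl ester 13 (not isolated), via cyclohexenedione 14 (not isolated)
Conditions: NaOCH2Ph (1.0 M in PhCH2OH, 4 equiv), THF, 60 °C; then AcOH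
Reagents that add atoms: none
Why: Proposed new method: benzyloxide adds to the lactone carbonyl of 12 and opens it to keto enoate 13, in which the E enol ether double bond inherited from the ring keeps the new benzyl ester on the same side as the CH2–CO–CH2OAr arm; the enolate at the aryloxy-bearing carbon then attacks the ester carbonyl (Claisen condensation), benzyloxide leaves, and dione 14 enolises to the resorcinol, held as its bis-phenoxide. The closest known reactions are the alkoxide-mediated Claisen cyclisations of 3,5-dioxo esters and of ring-opened 6-(acylmethyl)-4-methoxy-2-pyranones to phloroglucinol derivatives; what is new is an α-aryloxy ketone carbon as the nucleophile, which delivers the ring already bearing the diaryl ether. Ring B closes 6-exo-trig, the enolate carbon bonding to the ester carbon (B C4–B C3) with the carbonyl oxygen outside the ring. No stereocenter is set, since the single sp3 centre of 14 is lost on aromatisation. The step needs C-acylation by the aryloxymethyl carbon in preference to relactonisation or reaction at the chain C4 methylene: only the aryloxymethyl carbanion can reach the ester through a six-membered transition state, ring opening and enolate formation are reversible, and aromatisation to the bis-phenoxide is the one irreversible exit. Benzyloxide is chosen as the base so that transesterification or addition–elimination at the enol ether carbon can only return the same benzyl groups and the label on B C1 stays intact.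

**Step 8**
Reactants: 15 5-(benzyloxy)-2-[2-(methoxymethoxy)-3,4,5-trimethoxyphenoxy]benzene-1,3-diol
Product: 16 5-(benzyloxy)-1,3-dimethoxy-2-[2-(methoxymethoxy)-3,4,5-trimethoxyphenoxy]benzene
Conditions: Me2SO4, K2CO3, acetone, 56 °C
Reagents that add atoms: dimethyl sulfate, COS(=O)(=O)OC
Why: Williamson O-methylation with dimethyl sulfate and carbonate in acetone is the classical way to etherify phloroglucinol-type phenols on oxygen, not on carbon, and should cap B C3–OH and B C5–OH.

**Step 9**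
Reactants: 16 5-(benzyloxy)-1,3-dimethoxy-2-[2-(methoxymethoxy)-3,4,5-trimethoxyphenoxy]benzene
Product: 17 3,5-dimethoxy-4-[2-(methoxymethoxy)-3,4,5-trimethoxyphenoxy]phenol
Conditions: H2 (1 atm), Pd/C, EtOAc, rt
Reagents that add atoms: none
Why: Catalytic hydrogenolysis should cleave only the benzyl aryl ether and free B C1–OH, the methyl ethers, the acetal and the diaryl ether being inert.

**Step 10**
Reactants: 17 3,5-dimethoxy-4-[2-(methoxymethoxy)-3,4,5-trimethoxyphenoxy]phenol; 18 2-iodo-1,3,5-trimethoxybenzene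
Product: 19 1,3-dimethoxy-2-[2-(methoxymethoxy)-3,4,5-trimethoxyphenoxy]-5-(2,4,6-trimethoxyphenoxy)benzene
Conditions: 18 (2 equiv), CuI, picolinic acid, K3PO4, DMSO, 90 °C
Reagents that add atoms: none
Why: Ullmann diaryl ether synthesis with the copper/picolinic acid system, which tolerates ortho-substituted partners, should join the unhindered B C1 phenoxide to the di-ortho-methoxy iodide, the excess of 18 covering loss by hydrodeiodination.

**Step 11**
Reactants: 19 1,3-dimethoxy-2-[2-(methoxymethoxy)-3,4,5-trimethoxyphenoxy]-5-(2,4,6-trimethoxyphenoxy)benzene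
Product: 20 6-[2,6-dimethoxy-4-(2,4,6-trimethoxyphenoxy)phenoxy]-2,3,4-trimethoxyphenol
Conditions: ZnBr2, n-PrSH, CH2Cl2, 0 °C → rt
Reagents that add atoms: none
Why: Lewis acid-assisted acetal cleavage in the presence of a thiol should free C C6–OH within minutes, the thiol capturing the methoxymethyl cation before it can alkylate the electron-rich rings A and B.

**Step 12**
Reactants: 20 6-[2,6-dimethoxy-4-(2,4,6-trimethoxyphenoxy)phenoxy]-2,3,4-trimethoxyphenol; 21 4-bromo-2,6-dimethoxybenzaldehyde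
Product: 22 4-{6-[2,6-dimethoxy-4-(2,4,6-trimethoxyphenoxy)phenoxy]-2,3,4-trimethoxyphenoxy}-2,6-dimethoxybenzaldehyde
Conditions: 21 (1.5 equiv), CuI, picolinic acid, K3PO4, DMSO, 90 °C
Reagents that add atoms: none
Why: Ullmann ether synthesis of the crowded C C6 phenoxide should be helped by the para-formyl group, which activates the bromide and is at the same time the masked D C4 oxygen.

**Step 13**
Reactants: 22 4-{6-[2,6-dimethoxy-4-(2,4,6-trimethoxyphenoxy)phenoxy]-2,3,4-trimethoxyphenoxy}-2,6-dimethoxybenzaldehyde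
Product: 24 4-{6-[2,6-dimethoxy-4-(2,4,6-trimethoxyphenoxy)phenoxy]-2,3,4-trimethoxyphenoxy}-2,6-dimethoxyphenol, via aryl formate 23 (not isolated)
Conditions: mCPBA, CH2Cl2, 0 °C → rt; then K2CO3 (cat.), MeOH, rt
Reagents that add atoms: 3-chloroperoxybenzoic acid, OOC(=O)c1cccc(Cl)c1
Why: Baeyer–Villiger oxidation of a benzaldehyde flanked by two methoxy groups should proceed with aryl migration to the formate, and methanolysis then frees the hindered D C4 phenol.

**Step 14**
Reactants: 24 4-{6-[2,6-dimethoxy-4-(2,4,6-trimethoxyphenoxy)phenoxy]-2,3,4-trimethoxyphenoxy}-2,6-dimethoxyphenol; 25 2-bromo-4,6-dimethoxybenzaldehyde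
Product: 26 2-(4-{6-[2,6-dimethoxy-4-(2,4,6-trimethoxyphenoxy)phenoxy]-2,3,4-trimethoxyphenoxy}-2,6-dimethoxyphenoxy)-4,6-dimethoxybenzaldehyde
Conditions: 25 (1.5 equiv), CuI, picolinic acid, K3PO4, DMSO, 100 °C
Reagents that add atoms: none
Why: Ullmann ether synthesis of the 2,6-dimethoxyphenoxide with an ortho-formyl aryl bromide should benefit from the activating ortho-carbonyl group, which is also the masked E C6 oxygen.

**Step 15**
Reactants: 26 2-(4-{6-[2,6-dimethoxy-4-(2,4,6-trimethoxyphenoxy)phenoxy]-2,3,4-trimethoxyphenoxy}-2,6-dimethoxyphenoxy)-4,6-dimethoxybenzaldehyde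
Product: 28 2-(4-{6-[2,6-dimethoxy-4-(2,4,6-trimethoxyphenoxy)phenoxy]-2,3,4-trimethoxyphenoxy}-2,6-dimethoxyphenoxy)-4,6-dimethoxyphenol, via aryl formate 27 (not isolated)
Conditions: mCPBA, CH2Cl2, 0 °C → rt; then K2CO3 (cat.), MeOH, rt, under argon
Reagents that add atoms: 3-chloroperoxybenzoic acid, OOC(=O)c1cccc(Cl)c1
Why: Baeyer–Villiger oxidation with aryl migration (ring E carries ortho and para oxygen donors) and formate methanolysis should give the E C6 phenol, as in step 13.

**Step 16**
Reactants: 29 4-bromo-2,6-dimethoxyphenol; 30 5-iodo-1,2,3-trimethoxybenzene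
Product: 31 5-bromo-1,3-dimethoxy-2-(3,4,5-trimethoxyphenoxy)benzene
Conditions: 30 (1.5 equiv), CuI, picolinic acid, K3PO4, DMSO, 80 °C
Reagents that add atoms: none
Why: Ullmann ether synthesis should be chemoselective for the aryl iodide at this temperature, the bromine of 29 sitting para to a phenoxide oxygen and so being deactivated, which leaves the F C1 bromide in place.

**Step 17**
Reactants: 28 2-(4-{6-[2,6-dimethoxy-4-(2,4,6-trimethoxyphenoxy)phenoxy]-2,3,4-trimethoxyphenoxy}-2,6-dimethoxyphenoxy)-4,6-dimethoxyphenol; 31 5-bromo-1,3-dimethoxy-2-(3,4,5-trimethoxyphenoxy)benzene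
Product: 32 heptadecamethyl ether of 33 (rings A to G joined as in the target, all seventeen hydroxyls as OMe)
Conditions: 31 (1.5 equiv), CuI, picolinic acid, K3PO4, DMSO, 110 °C
Reagents that add atoms: none
Why: Ullmann ether synthesis in the polarity of a hindered electron-rich phenoxide with an unhindered 3,5-dimethoxyaryl bromide should form the last ether, E C6–O–F C1.

**Step 18**
Reactants: 32 heptadecamethyl ether of 33
Product: 33 CNP0351377.0 (heptamer of rings A to G with seventeen free hydroxyls)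
Conditions: BBr3 (excess), CH2Cl2, −78 °C → rt; then H2O, 0 °C, under argon
Reagents that add atoms: none
Why: Lewis acid ether cleavage by BBr3 should remove every methyl group by bromide attack at the methyl carbon, while the diaryl ether oxygens have no sp3 carbon to be attacked and should stay.

**Compound list**
1 | 2,3,4-trimethoxyphenol | COc1ccc(O)c(OC)c1OC | starting material
2 | 1,2,3-trimethoxy-4-(methoxymethoxy)benzene | COCOc1ccc(OC)c(OC)c1OC | intermediate
3 | [2-(methoxymethoxy)-3,4,5-trimethoxyphenyl]lithium | COCOc1c([Li])cc(OC)c(OC)c1OC | intermediate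
4 | dimethyl [2-(methoxymethoxy)-3,4,5-trimethoxyphenyl]boronate | COCOc1c(B(OC)OC)cc(OC)c(OC)c1OC | intermediate
5 | 2-(methoxymethoxy)-3,4,5-trimethoxyphenol | COCOc1c(O)cc(OC)c(OC)c1OC | intermediate
6 | 2-chloro-N-methoxy-N-methylacetamide | CON(C)C(=O)CCl | starting material
7 | N-methoxy-2-[2-(methoxymethoxy)-3,4,5-trimethoxyphenoxy]-N-methylacetamide | COCOc1c(OCC(=O)N(C)OC)cc(OC)c(OC)c1OC | intermediate
8 | 2,2,6-trimethyl-4H-1,3-dioxin-4-one | CC1=CC(=O)OC(C)(C)O1 | starting material
9 | 6-{3-[2-(methoxymethoxy)-3,4,5-trimethoxyphenoxy]-2-oxopropyl}-2,2-dimethyl-4H-1,3-dioxin-4-one | COCOc1c(OCC(=O)CC2=CC(=O)OC(C)(C)O2)cc(OC)c(OC)c1OC | intermediate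
10 | 6-[2-(methoxymethoxy)-3,4,5-trimethoxyphenoxy]-3,5-dioxohex-1-en-1-one (acylketene) | COCOc1c(OCC(=O)CC(=O)C=C=O)cc(OC)c(OC)c1OC | intermediate
11 | 4-hydroxy-6-{[2-(methoxymethoxy)-3,4,5-trimethoxyphenoxy]methyl}-2H-pyran-2-one | COCOc1c(OCC2=CC(O)=CC(=O)O2)cc(OC)c(OC)c1OC | intermediate
12 | 4-(benzyloxy)-6-{[2-(methoxymethoxy)-3,4,5-trimethoxyphenoxy]methyl}-2H-pyran-2-one | COCOc1c(OCC2=CC(OCc3ccccc3)=CC(=O)O2)cc(OC)c(OC)c1OC | intermediate
13 | benzyl (2E)-3-(benzyloxy)-6-[2-(methoxymethoxy)-3,4,5-trimethoxyphenoxy]-5-oxohex-2-enoate | COCOc1c(OCC(=O)C/C(OCc2ccccc2)=C\C(=O)OCc2ccccc2)cc(OC)c(OC)c1OC | intermediate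
14 | 5-(benzyloxy)-2-[2-(methoxymethoxy)-3,4,5-trimethoxyphenoxy]cyclohex-4-ene-1,3-dione (racemic) | COCOc1c(OC2C(=O)CC(OCc3ccccc3)=CC2=O)cc(OC)c(OC)c1OC | intermediate
15 | 5-(benzyloxy)-2-[2-(methoxymethoxy)-3,4,5-trimethoxyphenoxy]benzene-1,3-diol | COCOc1c(Oc2c(O)cc(OCc3ccccc3)cc2O)cc(OC)c(OC)c1OC | intermediate
16 | 5-(benzyloxy)-1,3-dimethoxy-2-[2-(methoxymethoxy)-3,4,5-trimethoxyphenoxy]benzene | COCOc1c(Oc2c(OC)cc(OCc3ccccc3)cc2OC)cc(OC)c(OC)c1OC | intermediate
17 | 3,5-dimethoxy-4-[2-(methoxymethoxy)-3,4,5-trimethoxyphenoxy]phenol | COCOc1c(Oc2c(OC)cc(O)cc2OC)cc(OC)c(OC)c1OC | intermediate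
18 | 2-iodo-1,3,5-trimethoxybenzene | COc1cc(OC)c(I)c(OC)c1 | starting material
19 | 1,3-dimethoxy-2-[2-(methoxymethoxy)-3,4,5-trimethoxyphenoxy]-5-(2,4,6-trimethoxyphenoxy)benzene | COCOc1c(Oc2c(OC)cc(Oc3c(OC)cc(OC)cc3OC)cc2OC)cc(OC)c(OC)c1OC | intermediate
20 | 6-[2,6-dimethoxy-4-(2,4,6-trimethoxyphenoxy)phenoxy]-2,3,4-trimethoxyphenol | Oc1c(Oc2c(OC)cc(Oc3c(OC)cc(OC)cc3OC)cc2OC)cc(OC)c(OC)c1OC | intermediate
21 | 4-bromo-2,6-dimethoxybenzaldehyde | COc1cc(Br)cc(OC)c1C=O | starting material
22 | 4-{6-[2,6-dimethoxy-4-(2,4,6-trimethoxyphenoxy)phenoxy]-2,3,4-trimethoxyphenoxy}-2,6-dimethoxybenzaldehyde | O=Cc1c(OC)cc(Oc2c(Oc3c(OC)cc(Oc4c(OC)cc(OC)cc4OC)cc3OC)cc(OC)c(OC)c2OC)cc1OC | intermediate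
23 | 4-{6-[2,6-dimethoxy-4-(2,4,6-trimethoxyphenoxy)phenoxy]-2,3,4-trimethoxyphenoxy}-2,6-dimethoxyphenyl formate | O=COc1c(OC)cc(Oc2c(Oc3c(OC)cc(Oc4c(OC)cc(OC)cc4OC)cc3OC)cc(OC)c(OC)c2OC)cc1OC | intermediate
24 | 4-{6-[2,6-dimethoxy-4-(2,4,6-trimethoxyphenoxy)phenoxy]-2,3,4-trimethoxyphenoxy}-2,6-dimethoxyphenol | Oc1c(OC)cc(Oc2c(Oc3c(OC)cc(Oc4c(OC)cc(OC)cc4OC)cc3OC)cc(OC)c(OC)c2OC)cc1OC | intermediate
25 | 2-bromo-4,6-dimethoxybenzaldehyde | COc1cc(Br)c(C=O)c(OC)c1 | starting material
26 | 2-(4-{6-[2,6-dimethoxy-4-(2,4,6-trimethoxyphenoxy)phenoxy]-2,3,4-trimethoxyphenoxy}-2,6-dimethoxyphenoxy)-4,6-dimethoxybenzaldehyde | O=Cc1c(OC)cc(OC)cc1Oc2c(OC)cc(Oc3c(Oc4c(OC)cc(Oc5c(OC)cc(OC)cc5OC)cc4OC)cc(OC)c(OC)c3OC)cc2OC | intermediate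
27 | 2-(4-{6-[2,6-dimethoxy-4-(2,4,6-trimethoxyphenoxy)phenoxy]-2,3,4-trimethoxyphenoxy}-2,6-dimethoxyphenoxy)-4,6-dimethoxyphenyl formate | O=COc1c(OC)cc(OC)cc1Oc2c(OC)cc(Oc3c(Oc4c(OC)cc(Oc5c(OC)cc(OC)cc5OC)cc4OC)cc(OC)c(OC)c3OC)cc2OC | intermediate
28 | 2-(4-{6-[2,6-dimethoxy-4-(2,4,6-trimethoxyphenoxy)phenoxy]-2,3,4-trimethoxyphenoxy}-2,6-dimethoxyphenoxy)-4,6-dimethoxyphenol | Oc1c(OC)cc(OC)cc1Oc2c(OC)cc(Oc3c(Oc4c(OC)cc(Oc5c(OC)cc(OC)cc5OC)cc4OC)cc(OC)c(OC)c3OC)cc2OC | intermediate
29 | 4-bromo-2,6-dimethoxyphenol | COc1cc(Br)cc(OC)c1O | starting material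
30 | 5-iodo-1,2,3-trimethoxybenzene | COc1cc(I)cc(OC)c1OC | starting material
31 | 5-bromo-1,3-dimethoxy-2-(3,4,5-trimethoxyphenoxy)benzene | COc1cc(Br)cc(OC)c1Oc1cc(OC)c(OC)c(OC)c1 | intermediate
32 | heptadecamethyl ether of 33 (rings A to G, all hydroxyls as OMe) | COc1cc(OC)c(Oc2cc(OC)c(Oc3cc(OC)c(OC)c(OC)c3Oc3cc(OC)c(Oc4cc(OC)cc(OC)c4Oc4cc(OC)c(Oc5cc(OC)c(OC)c(OC)c5)c(OC)c4)c(OC)c3)c(OC)c2)c(OC)c1 | intermediate
33 | CNP0351377.0 (rings A to G, seventeen free hydroxyls, six diaryl ethers) | Oc1cc(O)c(Oc2cc(O)c(Oc3cc(O)c(O)c(O)c3Oc3cc(O)c(Oc4cc(O)cc(O)c4Oc4cc(O)c(Oc5cc(O)c(O)c(O)c5)c(O)c4)c(O)c3)c(O)c2)c(O)c1 | target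

**Step count**
Total steps: 18. Longest linear sequence: 17 (steps 1 to 15, 17 and 18; step 16 is a one-step branch).

**Steps most likely to fail**

1. Step 7. The ring-opened species may relactonise or rest as the conjugated dienolate, so that closure of the aryloxymethyl carbanion onto the electron-rich enoate ester does not compete and prolonged heating only degrades the material. Fallback by known chemistry, setting out from compound 2 and returning at compound 16: directed ortho-lithiation of 2 (n-BuLi, THF, 0 °C) and quenching with iodine should give 1-iodo-3,4,5-trimethoxy-2-(methoxymethoxy)benzene F1. Purchased 2,6-dimethoxybenzene-1,4-diol is benzylated at its unhindered, more acidic hydroxyl (PhCH2Br, K2CO3, acetone) to give 4-(benzyloxy)-2,6-dimethoxyphenol F2. Ullmann coupling of F2 with F1 (CuI, picolinic acid, K3PO4, DMSO, 100 °C) forms the B C4–O–C C1 ether directly and should give 16, from which step 9 continues.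

2. Step 10. Oxidative addition of the doubly ortho-substituted, electron-rich iodide may be too slow, so that hydrodeiodination consumes 18 before the ether forms. Fallback with the roles of the partners reversed, setting out from compound 17 and returning at compound 19: 17 is converted with PhNTf2 and K2CO3 in THF into 3,5-dimethoxy-4-[2-(methoxymethoxy)-3,4,5-trimethoxyphenoxy]phenyl trifluoromethanesulfonate F3. Palladium-catalysed C–O coupling of F3 with purchased 2,4,6-trimethoxyphenol (Pd(OAc)2, 2-di-tert-butylphosphino-2',4',6'-triisopropylbiphenyl, K3PO4, PhMe, 100 °C) should give 19; here the hindered ring A is the nucleophile, the polarity that crowded diaryl ethers tolerate best.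

3. Step 17. Arylation of the crowded E C6 phenoxide by the unactivated bromide 31 may be too slow, with the phenol lost to oxidation at 110 °C. Fallback that adds rings F and G one at a time with an activated electrophile, setting out from compound 28 and returning at compound 32: Ullmann coupling of 28 with 21 (CuI, picolinic acid, K3PO4, DMSO, 90 °C) should give the hexamer aldehyde 4-[2-(4-{6-[2,6-dimethoxy-4-(2,4,6-trimethoxyphenoxy)phenoxy]-2,3,4-trimethoxyphenoxy}-2,6-dimethoxyphenoxy)-4,6-dimethoxyphenoxy]-2,6-dimethoxybenzaldehyde F4. Baeyer–Villiger oxidation (mCPBA, CH2Cl2) gives the corresponding hexamer aryl formate F5, and methanolysis (K2CO3, MeOH) gives the hexamer phenol with free F C4–OH F6. Ullmann coupling of F6 with purchased 5-bromo-1,2,3-trimethoxybenzene, the classical pairing of a 2,6-dimethoxyphenol with an unhindered bromide, then gives 32.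

**Further compounds**
F1 | step 7 | 1-iodo-3,4,5-trimethoxy-2-(methoxymethoxy)benzene | COCOc1c(I)cc(OC)c(OC)c1OC
F2 | step 7 | 4-(benzyloxy)-2,6-dimethoxyphenol | COc1cc(OCc2ccccc2)cc(OC)c1O
F3 | step 10 | 3,5-dimethoxy-4-[2-(methoxymethoxy)-3,4,5-trimethoxyphenoxy]phenyl trifluoromethanesulfonate | COCOc1c(Oc2c(OC)cc(OS(=O)(=O)C(F)(F)F)cc2OC)cc(OC)c(OC)c1OC
F4 | step 17 | hexamer aldehyde, 4-[2-(4-{6-[2,6-dimethoxy-4-(2,4,6-trimethoxyphenoxy)phenoxy]-2,3,4-trimethoxyphenoxy}-2,6-dimethoxyphenoxy)-4,6-dimethoxyphenoxy]-2,6-dimethoxybenzaldehyde | O=Cc1c(OC)cc(Oc2c(OC)cc(OC)cc2Oc3c(OC)cc(Oc4c(Oc5c(OC)cc(Oc6c(OC)cc(OC)cc6OC)cc5OC)cc(OC)c(OC)c4OC)cc3OC)cc1OC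
F5 | step 17 | hexamer aryl formate (formate ester of F6) | O=COc1c(OC)cc(Oc2c(OC)cc(OC)cc2Oc3c(OC)cc(Oc4c(Oc5c(OC)cc(Oc6c(OC)cc(OC)cc6OC)cc5OC)cc(OC)c(OC)c4OC)cc3OC)cc1OC
F6 | step 17 | hexamer phenol (rings A to F, free F C4–OH, all other oxygens as OMe) | Oc1c(OC)cc(Oc2c(OC)cc(OC)cc2Oc3c(OC)cc(Oc4c(Oc5c(OC)cc(Oc6c(OC)cc(OC)cc6OC)cc5OC)cc(OC)c(OC)c4OC)cc3OC)cc1OC
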